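The target is a cis-fused decalin (C5-H and C10-CH3 on the same face), and everything rests on cutting ring A at C1–C2 and C5–C10. An intramolecular Diels–Alder reaction of an open-chain trienone joins C1 of a methacryloyl dienophile to C2 of a 2-silyloxy diene and so closes rings A and B at once. It exploits the cis A/B junction (endo addition), the C3 oxygen (diene enol ether, later the handle for the C4 gem-dimethyl group) and C9, which serves as tether carbonyl chelated to the C8 ether taken from (R)-linalool. C9 is afterwards turned into a sulfone-bearing methylene that carries the farnesyl chain.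

Key step: step 6

Remark: the structure is read as (3S,5S,8R,9R,10S), a cis-fused decalin with C5-H, C10-CH3, C8-CH3, C3-OH and the C9 side chain on one face (β) and C8-OH and C9-H on the other (α); polypodane numbering of the target (ring A: C1–C5, C10; ring B: C5–C10; C11 on C9) is used for all intermediates.

Step 1
Reactants: 1 (R)-(−)-linalool
Product: 2 (3R)-3-(methoxymethoxy)-3,7-dimethylocta-1,6-diene
Conditions: MOMCl, iPr2NEt, Bu4NI (cat.), CH2Cl2, 40 °C
Reagents that add atoms: chloromethyl methyl ether, COCCl
Why: O-alkylation of the tertiary alcohol with the reactive α-chloro ether (MOM ether formation) should install a bidentate ether at the future C8 oxygen without touching the stereocentre.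

Step 2
Reactants: 2 (3R)-3-(methoxymethoxy)-3,7-dimethylocta-1,6-diene
Product: 4 (2R)-2-(methoxymethoxy)-2-methylpentanedial, via bis-ozonide 3 (not isolated)
Conditions: O3, CH2Cl2, −78 °C; then Me2S, −78 °C to rt
Reagents that add atoms: ozone, [O-][O+]=O
Why: Ozonolysis with reductive work-up should cleave both alkenes and leave the C5 and C9 aldehydes on either side of the intact quaternary C8.

Step 3
Reactants: 4 (2R)-2-(methoxymethoxy)-2-methylpentanedial; 5 3-(triphenylphosphoranylidene)butan-2-one
Product: 6 (2R,5E)-2-(methoxymethoxy)-2,6-dimethyl-7-oxooct-5-enal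
Conditions: 5 (1.0 equiv), CH2Cl2, 40 °C
Reagents that add atoms: none
Why: Wittig olefination with the stabilised, α-branched ylide should occur only at the unhindered C5 aldehyde (the C9 aldehyde sits on a quaternary carbon) and give the (E)-enone.

Step 4
Reactants: 6 (2R,5E)-2-(methoxymethoxy)-2,6-dimethyl-7-oxooct-5-enal; 7 2-bromopropene
Product: 8 (4R,7E)-3-hydroxy-4-(methoxymethoxy)-2,4,8-trimethyldeca-1,7-dien-9-one (both C3 epimers)
Conditions: CrCl2, NiCl2 (cat.), DMF, rt
Reagents that add atoms: none
Why: In the Nozaki–Hiyama–Kishi coupling the alkenylchromium species should add to the aldehyde and spare the enone; the new carbinol centre forms as a mixture that step 5 removes.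

Step 5
Reactants: 8 (4R,7E)-3-hydroxy-4-(methoxymethoxy)-2,4,8-trimethyldeca-1,7-dien-9-one
Product: 9 (4R,7E)-4-(methoxymethoxy)-2,4,8-trimethyldeca-1,7-diene-3,9-dione
Conditions: DMP, CH2Cl2, 0 °C to rt
Reagents that add atoms: none
Why: Dess–Martin oxidation of the allylic alcohol should give the α′-alkoxy isopropenyl ketone under neutral conditions that leave the MOM ether and the enone alone.

Step 6
Reactants: 9 (4R,7E)-4-(methoxymethoxy)-2,4,8-trimethyldeca-1,7-diene-3,9-dione
Product: 11 cis-fused cycloadduct 8α-(methoxymethoxy)-4,8β,10β-trimethyl-3-(triethylsilyloxy)-5βH-decal-3-en-9-one, via silyloxy diene 10 (not isolated)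
Conditions: Et3SiOTf, Et3N, CH2Cl2, −78 °C to 0 °C; then MgBr2·OEt2, CH2Cl2, −40 °C to 0 °C
Reagents that add atoms: triethylsilyl trifluoromethanesulfonate, CC[Si](CC)(CC)OS(=O)(=O)C(F)(F)F
Why: Silylation of the methyl ketone gives the 2-silyloxy diene, and MgBr2 chelated between the C9 carbonyl and the C8 methoxymethyl ether oxygen then triggers a concerted but asynchronous intramolecular Diels–Alder reaction in which the C1–C2 bond is the more advanced one. The closest known reaction types are the cycloadditions of 1,7,9-decatrien-3-ones and the chelation-controlled Diels–Alder reactions of α′-alkoxy enones. Ring A closes as the new cyclohexene by [4+2] union of C1=C10 with the diene C2=C3–C4=C5, and ring B closes at the same time as the six-membered tether ring (C6–C9) when C5 bonds to C10. The C5 and C10 centres should be set cis (C5-H and C10-CH3 on one face) by the endo transition state, in which the chelated tether carbonyl lies under the diene and the C10 methyl points away from the C4 methyl. Their absolute sense is controlled by C8: in the chelate the C8–O bond is coplanar with C9=O, C7 must leave toward the diene, and the C8 methyl is left on the face that also carries the C10 methyl. The step needs endo over exo and chelate over non-chelate selectivity, which the internal carbonyl activation, the bidentate ether and a temperature below that of the uncatalysed reaction should secure.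

Step 7
Reactants: 11 cis-fused cycloadduct (triethylsilyl enol ether)
Product: 12 8α-(methoxymethoxy)-4,4,8β,10β-tetramethyl-5βH-decalin-3,9-dione
Conditions: BnMe3NF, MeI, 4 Å MS, THF, 0 °C to rt
Reagents that add atoms: iodomethane, CI
Why: Fluoride cleavage of the silyl enol ether should give the C3/C4 enolate regiospecifically, which is C-methylated (regiospecific enolate alkylation) to the non-stereogenic C4 gem-dimethyl centre; the C9 ketone has no α-hydrogen.

Step 8
Reactants: 12 8α-(methoxymethoxy)-4,4,8β,10β-tetramethyl-5βH-decalin-3,9-dione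
Product: 13 3β-hydroxy-8α-(methoxymethoxy)-4,4,8β,10β-tetramethyl-5βH-decalin-9-one
Conditions: (R)-Me-CBS oxazaborolidine ((R)-1-methyl-3,3-diphenyltetrahydro-1H,3H-pyrrolo[1,2-c][1,3,2]oxazaborole, cat.), BH3·SMe2, THF, −20 °C; MeOH quench
Reagents that add atoms: none
Why: In the Corey–Bakshi–Shibata reduction the catalyst tells the quaternary C4 from the C2 methylene and should deliver hydride to give the (3S)-alcohol (3β-OH) under reagent control, while the C9 ketone between two quaternary carbons is not reduced.

Step 9
Reactants: 13 3β-hydroxy-8α-(methoxymethoxy)-4,4,8β,10β-tetramethyl-5βH-decalin-9-one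
Product: 15 8α-(methoxymethoxy)-4,4,8β,10β-tetramethyl-9-methylidene-5βH-decalin-3β-ol, via β-hydroxysilane 14 (not isolated)
Conditions: Me3SiCH2Li (3 equiv), THF, −78 °C to rt; aqueous work-up; then KH, THF, 50 °C
Reagents that add atoms: (trimethylsilyl)methyllithium, [Li]C[Si](C)(C)C
Why: Peterson olefination: the small primary carbanion should add to the non-enolisable C9 ketone and the β-hydroxysilane then undergoes syn-elimination with KH to the exocyclic alkene, so no stereocentre remains at C9.

Step 10
Reactants: 15 8α-(methoxymethoxy)-4,4,8β,10β-tetramethyl-9-methylidene-5βH-decalin-3β-ol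
Product: 17 8α-(methoxymethoxy)-4,4,8β,10β-tetramethyl-9-[(phenylsulfonyl)methylidene]-5βH-decalin-3β-ol, via β-iodo sulfone 16 (not isolated)
Conditions: PhSO2Na, I2, EtOAc–H2O, rt; then DBU, CH2Cl2, 0 °C
Reagents that add atoms: sodium benzenesulfinate, [Na+].[O-]S(=O)c1ccccc1
Why: Radical iodosulfonylation (sulfonyl radical to the CH2 terminus, iodine atom transfer to C9) followed by dehydroiodination, which can only run toward C11 because C8 and C10 are quaternary, should give the vinyl sulfone.

Step 11
Reactants: 17 8α-(methoxymethoxy)-4,4,8β,10β-tetramethyl-9-[(phenylsulfonyl)methylidene]-5βH-decalin-3β-ol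
Product: 18 4,4,8β,10β-tetramethyl-9-[(phenylsulfonyl)methylidene]-5βH-decalin-3β,8α-diol
Conditions: HCl (conc., cat.), MeOH, 45 °C
Reagents that add atoms: none
Why: Acid-catalysed acetal exchange (MOM cleavage) should free the tertiary C8 hydroxyl, the electron-poor vinyl sulfone protecting the allylic position from ionisation.

Step 12
Reactants: 18 4,4,8β,10β-tetramethyl-9-[(phenylsulfonyl)methylidene]-5βH-decalin-3β,8α-diol
Product: 19 4,4,8β,10β-tetramethyl-9β-[(phenylsulfonyl)methyl]-5βH,9αH-decalin-3β,8α-diol
Conditions: [Ir(cod)(PCy3)(py)]PF6 (cat.), H2, CH2Cl2, rt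
Reagents that add atoms: none
Why: Hydroxyl-directed hydrogenation: iridium bound to the α-oriented C8 hydroxyl should deliver hydrogen to the α-face of C9=C11, which sets C9 (9α-H, CH2SO2Ph β).

Step 13
Reactants: 19 4,4,8β,10β-tetramethyl-9β-[(phenylsulfonyl)methyl]-5βH,9αH-decalin-3β,8α-diol; 20 (2E,6E)-farnesyl bromide
Product: 21 11-(phenylsulfonyl) derivative of the target (both C11 epimers)
Conditions: n-BuLi (3.2 equiv), THF–HMPA, −78 °C; then 20, −78 °C to −20 °C
Reagents that add atoms: none
Why: Alkylation of the α-sulfonyl carbanion (both hydroxyls carried as lithium alkoxides) with the primary allylic bromide by SN2 displacement should form C11–C12 without allylic transposition; the C11 centre is removed in step 14.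

Step 14
Reactants: 21 11-(phenylsulfonyl) derivative of the target
Product: 22 target, (3S,5S,8R,9R,10S)-polypoda-13E,17E,21-triene-3β,8α-diol with cis A/B junction
Conditions: 6% Na(Hg), Na2HPO4, MeOH–THF, −20 °C
Reagents that add atoms: none
Why: Reductive desulfonylation with sodium amalgam should cleave the C–S bond of the non-allylic sulfone without moving or reducing the trisubstituted alkenes.

Compound list
1 | (R)-(−)-linalool, (3R)-3,7-dimethylocta-1,6-dien-3-ol | CC(C)=CCC[C@@](C=C)(C)O | starting material
2 | (3R)-3-(methoxymethoxy)-3,7-dimethylocta-1,6-diene | CC(C)=CCC[C@@](C=C)(C)OCOC | intermediate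
3 | bis-ozonide of 2 (both alkenes as 1,2,4-trioxolanes, mixture at the trioxolane carbons) | CC1(C)OC(CC[C@@](C2OCOO2)(C)OCOC)OO1 | intermediate
4 | (2R)-2-(methoxymethoxy)-2-methylpentanedial | O=CCC[C@@](C=O)(C)OCOC | intermediate
5 | 3-(triphenylphosphoranylidene)butan-2-one | CC(=O)C(C)=P(c1ccccc1)(c1ccccc1)c1ccccc1 | starting material
6 | (2R,5E)-2-(methoxymethoxy)-2,6-dimethyl-7-oxooct-5-enal | CC(=O)/C(C)=C/CC[C@@](C=O)(C)OCOC | intermediate
7 | 2-bromopropene | CC(Br)=C | starting material
8 | (4R,7E)-3-hydroxy-4-(methoxymethoxy)-2,4,8-trimethyldeca-1,7-dien-9-one (both C3 epimers) | CC(=O)/C(C)=C/CC[C@@](C(O)C(C)=C)(C)OCOC | intermediate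
9 | (4R,7E)-4-(methoxymethoxy)-2,4,8-trimethyldeca-1,7-diene-3,9-dione | CC(=O)/C(C)=C/CC[C@@](C(=O)C(C)=C)(C)OCOC | intermediate
10 | (4R,7E)-4-(methoxymethoxy)-2,4,8-trimethyl-9-(triethylsilyloxy)deca-1,7,9-trien-3-one | C=C(O[Si](CC)(CC)CC)/C(C)=C/CC[C@@](C(=O)C(C)=C)(C)OCOC | intermediate
11 | 8α-(methoxymethoxy)-4,8β,10β-trimethyl-3-(triethylsilyloxy)-5βH-decal-3-en-9-one (cis-fused) | O=C1[C@@]2(C)CCC(O[Si](CC)(CC)CC)=C(C)[C@H]2CC[C@@]1(C)OCOC | intermediate
12 | 8α-(methoxymethoxy)-4,4,8β,10β-tetramethyl-5βH-decalin-3,9-dione | O=C1[C@@]2(C)CCC(=O)C(C)(C)[C@H]2CC[C@@]1(C)OCOC | intermediate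
13 | 3β-hydroxy-8α-(methoxymethoxy)-4,4,8β,10β-tetramethyl-5βH-decalin-9-one | O=C1[C@@]2(C)CC[C@H](O)C(C)(C)[C@H]2CC[C@@]1(C)OCOC | intermediate
14 | 8α-(methoxymethoxy)-4,4,8β,10β-tetramethyl-9-[(trimethylsilyl)methyl]-5βH-decalin-3β,9-diol (C9 configuration immaterial) | C[Si](C)(C)CC1(O)[C@@]2(C)CC[C@H](O)C(C)(C)[C@H]2CC[C@@]1(C)OCOC | intermediate
15 | 8α-(methoxymethoxy)-4,4,8β,10β-tetramethyl-9-methylidene-5βH-decalin-3β-ol | C=C1[C@@]2(C)CC[C@H](O)C(C)(C)[C@H]2CC[C@@]1(C)OCOC | intermediate
16 | 9-iodo-8α-(methoxymethoxy)-4,4,8β,10β-tetramethyl-9-[(phenylsulfonyl)methyl]-5βH-decalin-3β-ol (C9 configuration immaterial) | O=S(=O)(c1ccccc1)CC1(I)[C@@]2(C)CC[C@H](O)C(C)(C)[C@H]2CC[C@@]1(C)OCOC | intermediate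
17 | 8α-(methoxymethoxy)-4,4,8β,10β-tetramethyl-9-[(phenylsulfonyl)methylidene]-5βH-decalin-3β-ol (alkene geometry immaterial) | O=S(=O)(c1ccccc1)C=C1[C@@]2(C)CC[C@H](O)C(C)(C)[C@H]2CC[C@@]1(C)OCOC | intermediate
18 | 4,4,8β,10β-tetramethyl-9-[(phenylsulfonyl)methylidene]-5βH-decalin-3β,8α-diol | O=S(=O)(c1ccccc1)C=C1[C@@]2(C)CC[C@H](O)C(C)(C)[C@H]2CC[C@@]1(C)O | intermediate
19 | 4,4,8β,10β-tetramethyl-9β-[(phenylsulfonyl)methyl]-5βH,9αH-decalin-3β,8α-diol | O=S(=O)(c1ccccc1)C[C@@H]1[C@@]2(C)CC[C@H](O)C(C)(C)[C@H]2CC[C@@]1(C)O | intermediate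
20 | (2E,6E)-farnesyl bromide | CC(C)=CCC/C(C)=C/CC/C(C)=C/CBr | starting material
21 | 11-(phenylsulfonyl) derivative of the target (both C11 epimers) | CC(C)=CCC/C(C)=C/CC/C(C)=C/CC([C@@H]1[C@@]2(C)CC[C@H](O)C(C)(C)[C@H]2CC[C@@]1(C)O)S(=O)(=O)c1ccccc1 | intermediate
22 | (3S,5S,8R,9R,10S)-polypoda-13E,17E,21-triene-3β,8α-diol, cis A/B junction | CC(C)=CCC/C(C)=C/CC/C(C)=C/CC[C@@H]1[C@@]2(C)CC[C@H](O)C(C)(C)[C@H]2CC[C@@]1(C)O | target

Total steps: 14. Longest linear sequence: 14 steps (from 1; compounds 5, 7 and 20 are commercial).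

Steps most likely to fail

First, step 6. Facial control may be lost if the unchelated thermal pathway competes, and the chelated transition state forces the C8 and C10 methyl groups into a 1,3-diaxial contact, which may slow the reaction and let exo addition intrude. The fallback brings in the C10 methyl after the cycloaddition; it sets out from 6 and comes back to the route at 11. Nozaki–Hiyama–Kishi coupling of 6 with vinyl bromide (CrCl2, NiCl2 cat., DMF) should give (4R,7E)-3-hydroxy-4-(methoxymethoxy)-4,8-dimethyldeca-1,7-dien-9-one F1 as a mixture of C3 epimers. Dess–Martin oxidation should then give (4R,7E)-4-(methoxymethoxy)-4,8-dimethyldeca-1,7-diene-3,9-dione F2 with a vinyl ketone as dienophile. Silylation as in step 6 gives (4R,7E)-4-(methoxymethoxy)-4,8-dimethyl-9-(triethylsilyloxy)deca-1,7,9-trien-3-one F3 in the flask, not isolated. MgBr2·OEt2 should then close 8α-(methoxymethoxy)-4,8β-dimethyl-3-(triethylsilyloxy)-5βH-decal-3-en-9-one F4 through a transition state that is free of the methyl–methyl contact; its C10 configuration does not matter. Deprotonation of the cycloadduct at C10, the only α-hydrogen of the C9 ketone (LDA, THF, −78 °C), and angular methylation with MeI, which in ring-fusion decalone enolates should enter on the C5-H face, comes back to the route at 11.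

Second, step 9. The C9 carbonyl lies between two quaternary carbons and may be sterically closed to the carbanion, so that the ketone is returned unchanged. The fallback sets out from 13 and comes back to the route at 15 in one operation: Tebbe methylenation with Cp2Ti(μ-Cl)(μ-CH2)AlMe2 (excess, pyridine, toluene–THF, −40 °C to rt). A small, oxophilic titanium methylidene transfers CH2 by [2+2] cycloaddition and cycloreversion instead of by carbanion addition, and the C3 hydroxyl is carried as a titanium alkoxide until work-up. New compounds on this way: none F0.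

Third, step 12. The crowded trisubstituted vinyl sulfone may fail to bind to iridium, or hydrogen may be delivered without guidance by O8, giving poor facial selectivity at C9. The fallback sets out from 18 and comes back to the route at 19 in one operation: alkoxide-directed conjugate reduction with NaAlH2(OCH2CH2OMe)2 in THF. The aluminium alkoxide formed at the C8 hydroxyl hands hydride intramolecularly to C9, the β-carbon of the vinyl sulfone, on the α-face, and the α-sulfonyl carbanion is protonated on work-up. New compounds on this way: none F0.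

Further compounds
F1 | step 6 | (4R,7E)-3-hydroxy-4-(methoxymethoxy)-4,8-dimethyldeca-1,7-dien-9-one | CC(=O)/C(C)=C/CC[C@@](C(O)C=C)(C)OCOC
F2 | step 6 | (4R,7E)-4-(methoxymethoxy)-4,8-dimethyldeca-1,7-diene-3,9-dione | CC(=O)/C(C)=C/CC[C@@](C(=O)C=C)(C)OCOC
F3 | step 6 | (4R,7E)-4-(methoxymethoxy)-4,8-dimethyl-9-(triethylsilyloxy)deca-1,7,9-trien-3-one | C=C(O[Si](CC)(CC)CC)/C(C)=C/CC[C@@](C(=O)C=C)(C)OCOC
F4 | step 6 | 8α-(methoxymethoxy)-4,8β-dimethyl-3-(triethylsilyloxy)-5βH-decal-3-en-9-one | O=C1C2CCC(O[Si](CC)(CC)CC)=C(C)[C@H]2CC[C@@]1(C)OCOC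
F0 | step 9 | none | none
F0 | step 12 | none | none
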